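## The problem

Compound 22 is a 3,3′-biflavanone: two 2-(4-methoxyphenyl)chroman-4-one units joined through C3–C3′. Four contiguous stereocentres (C2, C3, C3′, C2′, all R) lie on the chain O1–C2–C3–C3′–C2′–O1′ between two ketones. In each unit H-2 and H-3 are cis, the less stable arrangement of a 2,3-disubstituted chromanone, and the two units are homochiral. C3 and C3′ are α to the C4 and C4′ carbonyl groups: acid or base epimerises them to the trans series, and base also opens ring C by β-elimination of the O1 phenoxide, which would erase C2. These two centres therefore have to be made last and under neutral conditions. C2 and C2′ are p-methoxybenzylic ether carbons; they are open to ionisation but stable while no enolisable carbonyl is nearby, so they can be set early and can steer C3 and C3′ through the face their aryl groups cover. The two halves differ only at O-7 (free hydroxyl in unit 1, methyl ether in unit 2), a remote difference no late reagent can read, whereas O-5 and O-5′ are marked by their chelation to the neighbouring carbonyl. The feature that opens the key step is that each C4 is a carbonyl carbon between the aromatic carbon C4a of ring A and C3. It can therefore be carbon monoxide 16 placed between an aryl iodide carbon and an alkenyl–boron carbon, and C3 and C3′ are then the two carbons of a cis-diborated alkyne whose propargylic carbons carry the O1–C2 and O1′–C2′ aryl ether bonds.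

## Retrosynthesis

**C3–H and C3′–H.** These bonds are cut last, giving the E-configured 3,3′-bichromanylidene-4,4′-dione 21, which keeps only the two C2 centres. A late C3–C3′ coupling of two flavanone enolates was rejected because it is basic and would have to control four centres at once. In the E isomer the pseudo-twofold axis is perpendicular to the alkene plane, so both pseudoaxial 2-aryl groups cover the same face. Syn addition of hydrogen to the open face then gives the cis relation in both rings and R at C3 and C3′. In the Z isomer the two aryl groups lie on opposite faces and one ring would come out trans. The forward step must reduce a tetrasubstituted but doubly activated alkene without cleaving the benzylic C2–O1 bonds.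

**Protecting groups and alkene geometry.** Triol 21 comes from the fully protected E-enedione 20: benzyl ethers at O-5 and O-7 of unit 1, methyl ethers at O-5′ and O-7′ of unit 2. The O-7′ methyl group is the one wanted in 22 and is carried from the start. This replaces a late monomethylation of two equivalent 7-hydroxyls, which could only be statistical. The O-5′ methyl group is the only one peri to a carbonyl and falls to a chelating Lewis acid together with the benzyl ethers. Dealkylation is placed before the reduction, so that no C3–H is present when a Lewis acid is in the flask. Compound 20 is the geometric isomer of the Z-enedione 19. Z is what a cis-dimetalated alkyne delivers, and E should be the more stable isomer because it ends the parallel alignment of the two carbonyl groups.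

**The key disconnection.** In 19 the bonds C4a–C4 and C4–C3 and their primed counterparts are cut, and both C4 carbons are removed as carbon monoxide 16. This leaves the Z-diborylalkene 15 with two ortho-iodoaryl ethers. Neighbouring cuts are worse. Friedel–Crafts closure of C4–C4a needs strong acid, which ionises the C2–O1 ether. Closure of O1–C2 by conjugate addition would create C2 late and without control. Coupling without the one-carbon unit gives a five-membered 3-alkylidene-2,3-dihydrobenzofuran. The precursor has no ring C and no carbonyl group, and its only stereocentres are the two ether carbons. The forward reaction must insert 16 before the alkenyl group is transferred, on both sides, passing through the singly closed compounds 17 or 18.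

**The two C–B bonds.** Diborylalkene 15 is cut at both C–B bonds to the alkyne 13 and bis(pinacolato)diboron 14. A cis-diboration sets both boron atoms in one step with the geometry that ring closure on both sides requires. A stepwise hydrometalation would leave C3′ without a handle. The alkyne 13 is simpler by two boryl groups and the alkene geometry. The forward step has to tolerate two aryl iodides and a crowded alkyne.

**O1–C2 of unit 1.** The aryl ether bond of unit 1 in 13 is cut to the propargylic alcohol 12 and the iodophenol 4, for an etherification with inversion. A two-directional variant, making both ether bonds at once on a symmetric alkyne, would be shorter. It was set aside because it cannot tell the two ring A patterns apart. The forward step must displace at a p-methoxybenzylic centre without ionisation.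

**C2–C3 of unit 1.** Alcohol 12 is cut between the carbinol carbon and the alkyne to the terminal alkyne 10 and 4-methoxybenzaldehyde 5, with the zinc acetylide 11 as the nucleophile. Reduction chemistry at this carbon was not chosen, because a reducing catalyst would have to tell an aryl from an alkynyl group, whereas an aldehyde offers aryl against hydrogen. The existing centre in 10 lies across the linear alkyne and cannot interfere, so the catalyst alone must set the new centre.

**Unit 2.** Alkyne 10 is the desilylated form of 9, the ether of alcohol 8 with iodophenol 2, again made with inversion. Alcohol 8 is cut at the carbinol–alkyne bond to aldehyde 5 and ethynyltrimethylsilane 6 (through the zinc acetylide 7). The silyl group keeps the second alkyne terminus closed until unit 2 is in place.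

**The phenols.** Iodophenols 2 and 4 come from 3,5-dimethoxyphenol 1 and 3,5-bis(benzyloxy)phenol 3 by electrophilic iodination ortho to the free hydroxyl. The iodine marks the future C4a, and the ortho and para oxygens become O-5 and O-7.

## Roads not taken

**Alternative 1:** The cut is C3–C3′ together with two lactone C–O bonds. In the forward step two molecules of (E)-4-methoxycinnamic acid A1 are oxidised by a one-electron oxidant (a trivalent thallium carboxylate with a Lewis acid, or an anode) and join at their α-carbons; each carboxyl group traps the benzylic cation of the other half, giving the cis-fused dilactone A2.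
- Merits: the central bond and the relative configuration of four centres come in one step from a cheap acid, by a known reaction type. In the economy of making C3–C3′ it is better than the chosen plan, which needs two alkynylations for the same chain.
- Weak points: A2 is racemic and offers no handle for the absolute configuration. Its lactones are crossed, each carbonyl being tied through oxygen to the benzylic carbon of the other half, so neither lactone ring maps onto a ring C. Both must be opened, both phloroglucinol rings attached by acylation under strong acid, and ring C closed by substitution at a p-methoxybenzylic carbinol, where ionisation threatens the configuration that A2 had fixed. Neither ring A nor the difference at O-7 is addressed.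
- Against it the chosen plan sets absolute control at C2 and C2′ and ring closures that take place with both A rings already in position.

**Alternative 2:** The cut is O1–C8a and C4–C4a in both halves. Two molecules of the aryne released by fluoride from the silyl triflate A4 insert into the carboxyl C–O bonds of (2E,3E)-2,3-bis(4-methoxybenzylidene)succinic acid A3 to give the bis(2′-hydroxychalcone) A5.
- Merits: high convergence, an easily made diacid, and a favourable regiochemistry (oxygen adds to the aryne carbon remote from the 3-alkoxy group). It reaches the full carbon–oxygen skeleton in fewer steps than the chosen plan.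
- Weak points: no ring closes in the key step. A3 is also a 1,3-diene that can react with an aryne in other ways. From A5 both rings C would have to close by conjugate addition of the phenols, creating all four stereocentres at once with nothing to direct them. Equilibration favours trans rings, whereas 22 needs cis rings, homochiral halves and a single enantiomer. The two 7-oxygens remain equivalent.
- Against it the chosen plan sets C2 and C2′ by catalyst control before any ring exists, and C3 and C3′ by one face-selective hydrogenation.

**Alternative 3:** The cut is both C2–aryl bonds. 4-Methoxyphenylboronic acid A7 adds twice to the C2=C3 and C2′=C3′ bonds of the unsymmetrically protected 3,3′-bichromone A6 under a cationic divalent palladium catalyst with a chiral pyridine–oxazoline ligand, and enolate protonation gives the cis,cis-biflavanone A8.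
- Merits: all four stereocentres arise in one catalytic step, no displacement at a sensitive benzylic alcohol is needed, and A8 carries the same benzyl/methyl differentiation of the two halves as the chosen plan. If the double addition worked, this road would be shorter and equal in the treatment of O-7.
- Weak points: each chromone double bond of A6 bears the other chromone at its α-carbon, and conjugate arylation of such α-substituted, peri-alkoxylated chromones is slow. The second addition takes place next to the stereocentres of the first, so catalyst and substrate may oppose each other. C3 and C3′ arise by protonation in a medium that can also epimerise them to trans. A6 itself requires an unsymmetrical bichromone coupling.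
- Against it the chosen plan has ring closures that do not depend on addition to a hindered enone, and C3/C3′ centres made by syn hydrogenation under neutral conditions.

Key step: step 9

Remark on the chemistry: flavanone numbering is used; unit 1 (rings A, C, B) is the 5,7-dihydroxy half, unit 2 (rings A′, C′, B′) the 5′-hydroxy-7′-methoxy half.

Assumption: compounds 1, 3, 5, 6, 14 and 16 are bought; ProPhenol is 2,6-bis{[2-(hydroxydiphenylmethyl)pyrrolidin-1-yl]methyl}-4-methylphenol, and the antipode that gives the R carbinol is meant (written as S,S; its sense is to be checked on the first run).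

## Route

Step 1
Reactants: 1 3,5-dimethoxyphenol
Product: 2 2-iodo-3,5-dimethoxyphenol
Conditions: NIS (1.0 equiv), CH2Cl2, −20 → 0 °C
Reagents that add atoms: N-iodosuccinimide, O=C1CCC(=O)N1I
Why: Electrophilic aromatic iodination of a strongly activated phenol; attack ortho to the free hydroxyl and para to a methoxy group (C2) should be favoured over C4, which is flanked by two methoxy groups, and any 4-iodo isomer is removed by chromatography.

Step 2
Reactants: 3 3,5-bis(benzyloxy)phenol
Product: 4 3,5-bis(benzyloxy)-2-iodophenol
Conditions: NIS (1.0 equiv), CH2Cl2, −20 → 0 °C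
Reagents that add atoms: N-iodosuccinimide, O=C1CCC(=O)N1I
Why: The same electrophilic iodination; the two benzyloxy groups shield C4 more than methoxy groups do, so iodine should enter ortho to the free hydroxyl.

Step 3
Reactants: 5 4-methoxybenzaldehyde; 6 ethynyltrimethylsilane
Product: 8 (1R)-1-(4-methoxyphenyl)-3-(trimethylsilyl)prop-2-yn-1-ol, via methylzinc acetylide 7 (not isolated)
Conditions: 6 (3 equiv), Me2Zn (3 equiv), (S,S)-ProPhenol (10 mol%), Ph3P=O (20 mol%), toluene, 0 °C; then 5, 4 °C; aq. NH4Cl
Reagents that add atoms: dimethylzinc, C[Zn]C (its MeZn group is held only by intermediate 7)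
Why: Zinc–ProPhenol-catalysed enantioselective alkynylation of an aryl aldehyde; the dinuclear zinc catalyst binds aldehyde 5 and acetylide 7 and delivers the alkynyl group to one aldehyde face, so the carbinol centre is set as R by catalyst control.

Step 4
Reactants: 8 (1R)-1-(4-methoxyphenyl)-3-(trimethylsilyl)prop-2-yn-1-ol; 2 2-iodo-3,5-dimethoxyphenol
Product: 9 [(3S)-3-(2-iodo-3,5-dimethoxyphenoxy)-3-(4-methoxyphenyl)prop-1-yn-1-yl]trimethylsilane
Conditions: 2 (1.1 equiv), PPh3, DIAD, toluene, −20 → 0 °C
Reagents that add atoms: none
Why: Mitsunobu etherification; the acidic iodophenol attacks the alkoxyphosphonium ion in an SN2 step with inversion, so R alcohol 8 should give S ether 9. Toluene at low temperature disfavours ionisation of the p-methoxybenzylic centre.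

Step 5
Reactants: 9 [(3S)-3-(2-iodo-3,5-dimethoxyphenoxy)-3-(4-methoxyphenyl)prop-1-yn-1-yl]trimethylsilane
Product: 10 2-iodo-3,5-dimethoxy-1-{[(1R)-1-(4-methoxyphenyl)prop-2-yn-1-yl]oxy}benzene
Conditions: K2CO3 (cat.), MeOH–THF, 0 °C → rt
Reagents that add atoms: none
Why: Base-catalysed protodesilylation of an alkynylsilane; carbonate in methanol is too weak to deprotonate the propargylic C–H, so the stereocentre is untouched (S becomes R only because ethynyl ranks below aryl).

Step 6
Reactants: 10 2-iodo-3,5-dimethoxy-1-{[(1R)-1-(4-methoxyphenyl)prop-2-yn-1-yl]oxy}benzene; 5 4-methoxybenzaldehyde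
Product: 12 (1R,4S)-4-(2-iodo-3,5-dimethoxyphenoxy)-1,4-bis(4-methoxyphenyl)but-2-yn-1-ol, via methylzinc acetylide 11 (not isolated)
Conditions: Me2Zn (3 equiv), (S,S)-ProPhenol (20 mol%), Ph3P=O (40 mol%), toluene, 0 °C; then 5 (2 equiv), 4 °C; aq. NH4Cl
Reagents that add atoms: dimethylzinc, C[Zn]C (its MeZn group is held only by intermediate 11)
Why: The same zinc–ProPhenol alkynylation with a functionalised alkyne; the existing centre lies across the linear alkyne, so the catalyst alone should set the new carbinol as R. Aryl iodides do not react with dialkylzinc.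

Step 7
Reactants: 12 (1R,4S)-4-(2-iodo-3,5-dimethoxyphenoxy)-1,4-bis(4-methoxyphenyl)but-2-yn-1-ol; 4 3,5-bis(benzyloxy)-2-iodophenol
Product: 13 (1S,4S)-1-[3,5-bis(benzyloxy)-2-iodophenoxy]-4-(2-iodo-3,5-dimethoxyphenoxy)-1,4-bis(4-methoxyphenyl)but-2-yne
Conditions: 4 (1.2 equiv), PPh3, DIAD, toluene, −20 → 0 °C
Reagents that add atoms: none
Why: Second Mitsunobu etherification with inversion (R to S at the new ether carbon); any loss of fidelity would show as a diastereomer of 13, which can be separated.

Step 8
Reactants: 13 (1S,4S)-1-[3,5-bis(benzyloxy)-2-iodophenoxy]-4-(2-iodo-3,5-dimethoxyphenoxy)-1,4-bis(4-methoxyphenyl)but-2-yne; 14 bis(pinacolato)diboron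
Product: 15 (1R,2Z,4R)-1-[3,5-bis(benzyloxy)-2-iodophenoxy]-4-(2-iodo-3,5-dimethoxyphenoxy)-1,4-bis(4-methoxyphenyl)-2,3-bis(4,4,5,5-tetramethyl-1,3,2-dioxaborolan-2-yl)but-2-ene
Conditions: 14 (1.2 equiv), Pt(PPh3)4 (5 mol%), DMF, 80 °C
Reagents that add atoms: none
Why: Platinum-catalysed cis-diboration of an internal alkyne: the B–B bond adds to zerovalent platinum, the alkyne inserts syn and reductive elimination gives the Z-diborylalkene. The hindered, electron-rich aryl iodides should add to platinum far more slowly than the diboron does; the descriptors change to R,R by priority only.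

Step 9
Reactants: 15 (1R,2Z,4R)-1-[3,5-bis(benzyloxy)-2-iodophenoxy]-4-(2-iodo-3,5-dimethoxyphenoxy)-1,4-bis(4-methoxyphenyl)-2,3-bis(4,4,5,5-tetramethyl-1,3,2-dioxaborolan-2-yl)but-2-ene; 16 carbon monoxide
Product: 19 (2S,2′S,3Z)-5,7-bis(benzyloxy)-5′,7′-dimethoxy-2,2′-bis(4-methoxyphenyl)-[3,3′-bichromanylidene]-4,4′-dione, via ring-C-closed boryl enone 17 (not isolated), via ring-C′-closed boryl enone 18 (not isolated)
Conditions: 16 (5 bar), PdCl2(dppf) (10 mol%), K2CO3 (4 equiv), H2O (4 equiv), anisole, 80 °C
Reagents that add atoms: none
Why: Proposed new method: the closest known reaction is the intermolecular carbonylative Suzuki–Miyaura coupling of aryl iodides with alkenylboronates to aryl vinyl ketones, which is asked here to run twice and intramolecularly on a vicinal diborylalkene. Zerovalent palladium adds into each C4a–I bond, 16 inserts to give an aroylpalladium iodide, carbonate-assisted transmetalation moves the neighbouring alkenyl carbon (C3 or C3′) from boron to palladium with retention, and reductive elimination forms C4–C3. Each ring C closes from a seven-membered acyl(alkenyl)palladacycle, a [5+1]-type annulation with 16 as the one-carbon unit, and the two closures follow one another through 17 or 18. No stereocentre is formed, C2 and C2′ are not touched, and the cis relation of the two boron atoms becomes the Z geometry of 19. The selectivity needed is insertion of 16 before transmetalation, since direct coupling would close a five-membered 3-alkylidene-2,3-dihydrobenzofuran; it is secured by the pressure of 16, by the fast migration of an electron-rich aryl group, and by the slow transmetalation of a tetrasubstituted pinacol boronate. The wide-bite-angle ligand dppf favours the acyl complex and its reductive elimination, and suspended carbonate in anisole should be mild enough to leave the C2–H bonds alone.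

Step 10
Reactants: 19 (2S,2′S,3Z)-5,7-bis(benzyloxy)-5′,7′-dimethoxy-2,2′-bis(4-methoxyphenyl)-[3,3′-bichromanylidene]-4,4′-dione
Product: 20 (2S,2′S,3E)-5,7-bis(benzyloxy)-5′,7′-dimethoxy-2,2′-bis(4-methoxyphenyl)-[3,3′-bichromanylidene]-4,4′-dione
Conditions: I2 (10 mol%), CH2Cl2, visible light, rt
Reagents that add atoms: none
Why: Iodine-atom-catalysed cis–trans isomerisation of an ene-1,4-dione: reversible addition of an iodine atom to C3=C3′ gives a tertiary α-keto radical that rotates before it loses iodine. The E isomer should be favoured because it separates the two parallel carbonyl dipoles and the C2–H/C2′–H contact; no stereocentre is involved.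

Step 11
Reactants: 20 (2S,2′S,3E)-5,7-bis(benzyloxy)-5′,7′-dimethoxy-2,2′-bis(4-methoxyphenyl)-[3,3′-bichromanylidene]-4,4′-dione
Product: 21 (2S,2′S,3E)-5,5′,7-trihydroxy-7′-methoxy-2,2′-bis(4-methoxyphenyl)-[3,3′-bichromanylidene]-4,4′-dione
Conditions: BCl3 (8 equiv), C6HMe5 (6 equiv), CH2Cl2, −78 → 0 °C; MeOH, then aq. NaHCO3
Reagents that add atoms: none
Why: Lewis-acid dealkylation: BCl3 with pentamethylbenzene as benzyl-cation trap cleaves both benzyl ethers, and boron chelated between O-5′ and the C4′ carbonyl cleaves the peri methyl ether. The non-chelated methoxy groups at C7′ and on the two 4-methoxyphenyl rings should stay, and no C3–H is yet present to epimerise.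

Step 12
Reactants: 21 (2S,2′S,3E)-5,5′,7-trihydroxy-7′-methoxy-2,2′-bis(4-methoxyphenyl)-[3,3′-bichromanylidene]-4,4′-dione
Product: 22 (2R,2′R,3R,3′R)-5,5′,7-trihydroxy-7′-methoxy-2,2′-bis(4-methoxyphenyl)-[3,3′-bichromane]-4,4′-dione
Conditions: H2 (1 atm), Pd/C (10%), EtOAc, rt
Reagents that add atoms: none
Why: Heterogeneous syn hydrogenation of the activated tetrasubstituted alkene; in the E isomer both pseudoaxial 2-aryl groups cover the same face, so both hydrogens should add to the other face, giving H-2/H-3 cis in each ring and R at C3 and C3′ (substrate control by C2 and C2′). Neutral conditions avoid epimerisation α to the ketones.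

## Compound list

1 | 3,5-dimethoxyphenol | COc1cc(O)cc(OC)c1 | starting material
2 | 2-iodo-3,5-dimethoxyphenol | COc1cc(O)c(I)c(OC)c1 | intermediate
3 | 3,5-bis(benzyloxy)phenol | Oc1cc(OCc2ccccc2)cc(OCc2ccccc2)c1 | starting material
4 | 3,5-bis(benzyloxy)-2-iodophenol | Oc1cc(OCc2ccccc2)cc(OCc2ccccc2)c1I | intermediate
5 | 4-methoxybenzaldehyde | COc1ccc(C=O)cc1 | starting material
6 | ethynyltrimethylsilane | C#C[Si](C)(C)C | starting material
7 | methyl[(trimethylsilyl)ethynyl]zinc (not isolated) | C[Zn]C#C[Si](C)(C)C | intermediate
8 | (1R)-1-(4-methoxyphenyl)-3-(trimethylsilyl)prop-2-yn-1-ol | COc1ccc([C@@H](O)C#C[Si](C)(C)C)cc1 | intermediate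
9 | [(3S)-3-(2-iodo-3,5-dimethoxyphenoxy)-3-(4-methoxyphenyl)prop-1-yn-1-yl]trimethylsilane | COc1ccc([C@@H](C#C[Si](C)(C)C)Oc2cc(OC)cc(OC)c2I)cc1 | intermediate
10 | 2-iodo-3,5-dimethoxy-1-{[(1R)-1-(4-methoxyphenyl)prop-2-yn-1-yl]oxy}benzene | COc1ccc([C@@H](C#C)Oc2cc(OC)cc(OC)c2I)cc1 | intermediate
11 | methyl[(3S)-3-(2-iodo-3,5-dimethoxyphenoxy)-3-(4-methoxyphenyl)prop-1-yn-1-yl]zinc (not isolated) | COc1ccc([C@@H](C#C[Zn]C)Oc2cc(OC)cc(OC)c2I)cc1 | intermediate
12 | (1R,4S)-4-(2-iodo-3,5-dimethoxyphenoxy)-1,4-bis(4-methoxyphenyl)but-2-yn-1-ol | COc1ccc([C@@H](O)C#C[C@@H](Oc2cc(OC)cc(OC)c2I)c2ccc(OC)cc2)cc1 | intermediate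
13 | (1S,4S)-1-[3,5-bis(benzyloxy)-2-iodophenoxy]-4-(2-iodo-3,5-dimethoxyphenoxy)-1,4-bis(4-methoxyphenyl)but-2-yne | COc1ccc([C@@H](C#C[C@@H](Oc2cc(OC)cc(OC)c2I)c2ccc(OC)cc2)Oc2cc(OCc3ccccc3)cc(OCc3ccccc3)c2I)cc1 | intermediate
14 | bis(pinacolato)diboron | CC1(C)OB(B2OC(C)(C)C(C)(C)O2)OC1(C)C | starting material
15 | (1R,2Z,4R)-1-[3,5-bis(benzyloxy)-2-iodophenoxy]-4-(2-iodo-3,5-dimethoxyphenoxy)-1,4-bis(4-methoxyphenyl)-2,3-bis(4,4,5,5-tetramethyl-1,3,2-dioxaborolan-2-yl)but-2-ene | COc1ccc([C@@H](/C(B2OC(C)(C)C(C)(C)O2)=C(B2OC(C)(C)C(C)(C)O2)\[C@@H](Oc2cc(OC)cc(OC)c2I)c2ccc(OC)cc2)Oc2cc(OCc3ccccc3)cc(OCc3ccccc3)c2I)cc1 | intermediate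
16 | carbon monoxide | [C-]#[O+] | starting material
17 | (2S,3E)-5,7-bis(benzyloxy)-3-[(2R)-2-(2-iodo-3,5-dimethoxyphenoxy)-2-(4-methoxyphenyl)-1-(4,4,5,5-tetramethyl-1,3,2-dioxaborolan-2-yl)ethylidene]-2-(4-methoxyphenyl)chroman-4-one (ring C closed, not isolated) | COc1ccc([C@@H]2Oc3cc(OCc4ccccc4)cc(OCc4ccccc4)c3C(=O)/C2=C(B2OC(C)(C)C(C)(C)O2)/[C@@H](Oc2cc(OC)cc(OC)c2I)c2ccc(OC)cc2)cc1 | intermediate
18 | (2S,3E)-3-{(2R)-2-[3,5-bis(benzyloxy)-2-iodophenoxy]-2-(4-methoxyphenyl)-1-(4,4,5,5-tetramethyl-1,3,2-dioxaborolan-2-yl)ethylidene}-5,7-dimethoxy-2-(4-methoxyphenyl)chroman-4-one (ring C′ closed, not isolated) | COc1ccc([C@@H](/C(B2OC(C)(C)C(C)(C)O2)=C2/C(=O)c3c(OC)cc(OC)cc3O[C@H]2c2ccc(OC)cc2)Oc2cc(OCc3ccccc3)cc(OCc3ccccc3)c2I)cc1 | intermediate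
19 | (2S,2′S,3Z)-5,7-bis(benzyloxy)-5′,7′-dimethoxy-2,2′-bis(4-methoxyphenyl)-[3,3′-bichromanylidene]-4,4′-dione | COc1ccc([C@@H]2Oc3cc(OCc4ccccc4)cc(OCc4ccccc4)c3C(=O)/C2=C2\C(=O)c3c(OC)cc(OC)cc3O[C@H]2c2ccc(OC)cc2)cc1 | intermediate
20 | (2S,2′S,3E)-5,7-bis(benzyloxy)-5′,7′-dimethoxy-2,2′-bis(4-methoxyphenyl)-[3,3′-bichromanylidene]-4,4′-dione | COc1ccc([C@@H]2Oc3cc(OCc4ccccc4)cc(OCc4ccccc4)c3C(=O)/C2=C2/C(=O)c3c(OC)cc(OC)cc3O[C@H]2c2ccc(OC)cc2)cc1 | intermediate
21 | (2S,2′S,3E)-5,5′,7-trihydroxy-7′-methoxy-2,2′-bis(4-methoxyphenyl)-[3,3′-bichromanylidene]-4,4′-dione | COc1ccc([C@@H]2Oc3cc(O)cc(O)c3C(=O)/C2=C2/C(=O)c3c(O)cc(OC)cc3O[C@H]2c2ccc(OC)cc2)cc1 | intermediate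
22 | (2R,2′R,3R,3′R)-5,5′,7-trihydroxy-7′-methoxy-2,2′-bis(4-methoxyphenyl)-[3,3′-bichromane]-4,4′-dione (CNP0184936.2) | COc1ccc([C@@H]2Oc3cc(O)cc(O)c3C(=O)[C@@H]2[C@H]2C(=O)c3c(O)cc(OC)cc3O[C@H]2c2ccc(OC)cc2)cc1 | target

## Step count and least certain steps

Total: 12 steps. Longest linear sequence: 10 steps (steps 3 to 12, from 5 and 6); steps 1 and 2 are one-step branches.

**Step 9 (key step).** Several processes can take the material away.
- Transfer of the alkenyl group before insertion of 16 would close five-membered rings.
- The second closure may stall, because after the first one the remaining boronate sits on an electron-poor enone and can be lost by protodeboronation.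
- Carbonate may remove the C2–H, which is γ to the new ketone, and move the double bond into ring C with loss of the C2 configuration.
- Zerovalent palladium may ionise the allylic aryl ether.

The fallback uses known reactions and sets out from 15. Palladium-catalysed reductive carbonylation with 16 and Et3SiH (Pd(OAc)2/dppf, Na2CO3, DMF) should turn both aryl iodides into aldehydes, the silane trapping the aroylpalladium before the boronate can, to give the dialdehyde F1. Addition of each alkenyl boronate to its neighbouring aldehyde, catalysed by the monovalent rhodium complex [Rh(cod)OH]2 in aqueous dioxane, would close both rings as the Z-diol F2 (mixture of carbinol epimers). Oxidation with Dess–Martin periodinane would return to the route at 19.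

**Step 8.** The aryl iodides may add oxidatively to platinum, ending the catalysis or removing iodine, and the crowded alkyne may insert too slowly. A smaller platinum complex such as Pt(PPh3)2(C2H4) answers the crowding within the step. The fallback sets out from 13: iodine–magnesium exchange with iPrMgCl·LiCl (THF, −30 °C) and a quench with DMF give the dialdehyde F3, which has no carbon–iodine bond. Its platinum-catalysed diboration gives F1, and the rhodium addition and oxidation described for step 9 lead through F2 back to the route at 19.

**Step 4 (and, in the same way, step 7).** Partial ionisation of the alkoxyphosphonium ion at the p-methoxybenzylic, propargylic carbon would erode the enantiomeric purity. In step 7 the same process only produces a separable diastereomer. The fallback sets out from 5. Ethynylmagnesium bromide gives the racemic alcohol F4, and methyl chloroformate with pyridine gives the racemic carbonate F5. A copper-catalysed enantioselective propargylic etherification with phenol 2 (monovalent copper triflate, a chiral pybox ligand chosen for the R ether, iPr2NEt) would then proceed through a copper allenylidene, in which the cation-stabilising aryl group is an asset, and return to the route at 10.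

**Step 10.** Iodine atoms may fail to add to the shielded tetrasubstituted alkene, or light may set up a mixture of isomers instead of full conversion. The fallback sets out from 19 and does not need the E isomer. Dealkylation as in step 11 gives the Z-triol F6. Zinc dust in acetic acid–THF at 0 °C would reduce the enedione to the bis-enol, and kinetic protonation of each enol on the face opposite its own 2-aryl group should give the cis ring in both units whatever the alkene geometry, returning to the route at 22.

**Step 11.** The Lewis acid may ionise the p-methoxybenzylic C2–O1 bond (ring opening and loss of C2 configuration), or cleavage of the chelated methyl ether may remain incomplete. The fallback sets out from 20 and inverts the order. Hydrogenation over Pd/C reduces the alkene as in step 12 and removes both benzyl groups to give F7. The peri methyl ether is then cleaved with the mild chelating reagent MgI2·OEt2 in THF, returning to the route at 22; the price is that C3–H is exposed to a weak Lewis acid.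

**Step 12.** Hydrogen may be delivered through enol intermediates instead of by syn addition, which weakens facial control, or the benzylic C2–O1 bonds may undergo hydrogenolysis on long exposure. The fallback sets out from 21 and uses the zinc–acetic acid reduction with kinetic protonation described for step 10, returning at 22 without any new compound.

## Further compounds

F1 | step 9 | 2-{[(1R,2Z,4R)-4-(2-formyl-3,5-dimethoxyphenoxy)-1,4-bis(4-methoxyphenyl)-2,3-bis(4,4,5,5-tetramethyl-1,3,2-dioxaborolan-2-yl)but-2-en-1-yl]oxy}-4,6-bis(benzyloxy)benzaldehyde | COc1ccc([C@@H](/C(B2OC(C)(C)C(C)(C)O2)=C(B2OC(C)(C)C(C)(C)O2)\[C@@H](Oc2cc(OC)cc(OC)c2C=O)c2ccc(OC)cc2)Oc2cc(OCc3ccccc3)cc(OCc3ccccc3)c2C=O)cc1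
F2 | step 9 | (2S,2′S,3Z)-5,7-bis(benzyloxy)-5′,7′-dimethoxy-2,2′-bis(4-methoxyphenyl)-[3,3′-bichromanylidene]-4,4′-diol (C4 and C4′ epimers) | COc1ccc([C@@H]2Oc3cc(OCc4ccccc4)cc(OCc4ccccc4)c3C(O)/C2=C2\C(O)c3c(OC)cc(OC)cc3O[C@H]2c2ccc(OC)cc2)cc1
F3 | step 8 | 2-{[(1S,4S)-4-(2-formyl-3,5-dimethoxyphenoxy)-1,4-bis(4-methoxyphenyl)but-2-yn-1-yl]oxy}-4,6-bis(benzyloxy)benzaldehyde | COc1ccc([C@@H](C#C[C@@H](Oc2cc(OC)cc(OC)c2C=O)c2ccc(OC)cc2)Oc2cc(OCc3ccccc3)cc(OCc3ccccc3)c2C=O)cc1
F4 | step 4 | rac-1-(4-methoxyphenyl)prop-2-yn-1-ol | COc1ccc(C(O)C#C)cc1
F5 | step 4 | rac-methyl 1-(4-methoxyphenyl)prop-2-yn-1-yl carbonate | COC(=O)OC(C#C)c1ccc(OC)cc1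
F6 | step 10 | (2S,2′S,3Z)-5,5′,7-trihydroxy-7′-methoxy-2,2′-bis(4-methoxyphenyl)-[3,3′-bichromanylidene]-4,4′-dione | COc1ccc([C@@H]2Oc3cc(O)cc(O)c3C(=O)/C2=C2\C(=O)c3c(O)cc(OC)cc3O[C@H]2c2ccc(OC)cc2)cc1
F7 | step 11 | (2R,2′R,3R,3′R)-5,7-dihydroxy-5′,7′-dimethoxy-2,2′-bis(4-methoxyphenyl)-[3,3′-bichromane]-4,4′-dione | COc1ccc([C@@H]2Oc3cc(O)cc(O)c3C(=O)[C@@H]2[C@H]2C(=O)c3c(OC)cc(OC)cc3O[C@H]2c2ccc(OC)cc2)cc1
F0 | step 12 | none | none
A1 | alternative 1 | (E)-4-methoxycinnamic acid | COc1ccc(/C=C/C(=O)O)cc1
A2 | alternative 1 | exo,exo cis-fused 2,6-bis(4-methoxyphenyl)-3,7-dioxabicyclo[3.3.0]octane-4,8-dione | COc1ccc([C@@H]2OC(=O)[C@@H]3[C@H]2C(=O)O[C@H]3c2ccc(OC)cc2)cc1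
A3 | alternative 2 | (2E,3E)-2,3-bis(4-methoxybenzylidene)succinic acid | COc1ccc(/C=C(C(=O)O)\C(C(=O)O)=C/c2ccc(OC)cc2)cc1
A4 | alternative 2 | 3,5-bis(benzyloxy)-2-(trimethylsilyl)phenyl trifluoromethanesulfonate | C[Si](C)(C)c1c(OS(=O)(=O)C(F)(F)F)cc(OCc2ccccc2)cc1OCc1ccccc1
A5 | alternative 2 | (2E,3E)-2,3-bis(4-methoxybenzylidene)-1,4-bis[2-hydroxy-4,6-bis(benzyloxy)phenyl]butane-1,4-dione | COc1ccc(/C=C(C(=O)c2c(O)cc(OCc3ccccc3)cc2OCc2ccccc2)\C(C(=O)c2c(O)cc(OCc3ccccc3)cc2OCc2ccccc2)=C/c2ccc(OC)cc2)cc1
A6 | alternative 3 | 5,7-bis(benzyloxy)-5′,7′-dimethoxy-4H,4′H-[3,3′-bichromene]-4,4′-dione | O=c1c(-c2coc3cc(OC)cc(OC)c3c2=O)coc2cc(OCc3ccccc3)cc(OCc3ccccc3)c12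
A7 | alternative 3 | 4-methoxyphenylboronic acid | COc1ccc(B(O)O)cc1
A8 | alternative 3 | (2R,2′R,3R,3′R)-5,7-bis(benzyloxy)-5′,7′-dimethoxy-2,2′-bis(4-methoxyphenyl)-[3,3′-bichromane]-4,4′-dione | COc1ccc([C@@H]2Oc3cc(OCc4ccccc4)cc(OCc4ccccc4)c3C(=O)[C@@H]2[C@H]2C(=O)c3c(OC)cc(OC)cc3O[C@H]2c2ccc(OC)cc2)cc1
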